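**Retrosynthetic overview**
1. Target 33 ⇒ 8β-alcohol 25 + Z-acid 31 (C8–O ester formed with inversion); the methylenes C13 and C3 and the vinyl C1=C2 are unfolded to a lactone CH2, a C15 aldehyde and a C1 aldehyde.
2. The trans 6α,12-lactone is the syn-hydration pattern of a C6=C7 alkene carrying the C11–C12 arm on C7 ⇒ cyclohexene diol 13.
3. Key disconnection: cyclohexene C5–C10 by an intramolecular Diels–Alder reaction forming C8–C9 and C5–C10; the diene C8=C7–C6=C5 is the amine-bound cross-trienamine of 3-(alkoxymethyl)-2,4-dienal 9, the dienophile C9=C10 a tethered 2-substituted acrylate.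
4. Enabling feature: in ring C5–C10 the two-carbon unit C9–C10 is flanked by the four-carbon unit C5–C8; C7 bears the C11–C12 acetaldehyde arm (enamine handle), and the 1,3-cis branches C14 (on C10, alcohol level) and C15 (via C4 on C5, aldehyde level) can be tied as one six-membered cyclic acetal, the tether.
5. Ring order: cyclohexene plus temporary tetrahydropyran together (step 7), γ-lactone (step 9), tetrahydropyran opened (step 11); 9 comes from iodo-enal 4 and alkyne acetal 7 by Suzuki–Miyaura coupling.

Key step: step 7

Remark: elemanolide numbering is used (ring C5–C10; vinyl C1=C2 and C14 on C10; C4 with methylene C3 and hydroxymethyl C15 on C5; lactone C11–C13; β = face of C14; target = 5S,6R,7R,8S,10R); the acetal carbon C15 of 7–18 is formed without control, carried as both epimers and ceases to be stereogenic in step 12; commercial 6 is assumed to be freed from its methanol–water stabiliser before use; PMB = (4-methoxyphenyl)methyl, TBS = tert-butyldimethylsilyl.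

Step 1
Reactants: 1 but-2-yne-1,4-diol
Product: 2 4-[(4-methoxyphenyl)methoxy]but-2-yn-1-ol
Conditions: 1 (3 equiv), NaH (1 equiv), 4-methoxybenzyl chloride (1 equiv), THF/DMF, 0 → 25 °C
Reagents that add atoms: 4-methoxybenzyl chloride, COc1ccc(CCl)cc1
Why: Williamson etherification of the symmetrical diol used in excess should give mainly the mono-ether, and no stereocentre is involved.

Step 2
Reactants: 2 4-[(4-methoxyphenyl)methoxy]but-2-yn-1-ol
Product: 3 4-[(4-methoxyphenyl)methoxy]but-2-ynal
Conditions: MnO2 (10 equiv), CH2Cl2, 25 °C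
Reagents that add atoms: none
Why: MnO2 oxidises the propargylic alcohol selectively to the ynal and leaves the PMB ether untouched.

Step 3
Reactants: 3 4-[(4-methoxyphenyl)methoxy]but-2-ynal
Product: 4 (2Z)-3-iodo-4-[(4-methoxyphenyl)methoxy]but-2-enal
Conditions: NaI (1.5 equiv), AcOH, 25 °C
Reagents that add atoms: sodium iodide, [Na+].[I-]
Why: Conjugate hydroiodination of the ynal puts iodide on the β-carbon (C7) by anti addition, which makes C7 a cross-coupling site; the alkene geometry is irrelevant later.

Step 4
Reactants: 5 methyl 2-(hydroxymethyl)prop-2-enoate; 6 (1Z)-1-methoxybut-1-en-3-yne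
Product: 7 methyl 2-{[(1-methoxybut-3-yn-1-yl)oxy]methyl}prop-2-enoate
Conditions: pyridinium 4-toluenesulfonate (5 mol%), CH2Cl2, 0 → 25 °C
Reagents that add atoms: none
Why: Acid-catalysed addition of the alcohol to the enol ether (protonation next to the alkyne, capture of the oxocarbenium ion at C15) gives the mixed acetal that later serves as tether, C15 being formed without control.

Step 5
Reactants: 7 methyl 2-{[(1-methoxybut-3-yn-1-yl)oxy]methyl}prop-2-enoate
Product: 8 (E)-alkenyl pinacolboronate of 7 (boron on C6)
Conditions: pinacolborane (1.2 equiv), Cp2Zr(H)Cl (10 mol%), Et3N (10 mol%), CH2Cl2, 25 °C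
Reagents that add atoms: pinacolborane, [H]B1OC(C)(C)C(C)(C)O1
Why: Zirconium-catalysed syn hydroboration of the terminal alkyne is anti-Markovnikov and gives the (E)-alkenylboronate (C5=C6), the electron-poor acrylate and the acetal being inert to pinacolborane.

Step 6
Reactants: 8 (E)-alkenyl pinacolboronate; 4 (2Z)-3-iodo-4-[(4-methoxyphenyl)methoxy]but-2-enal
Product: 9 (3E,5E)-dienal carrying the acetal-tethered acrylate
Conditions: Pd(PPh3)4 (5 mol%), K3PO4 (3 equiv), THF/H2O, 25 °C
Reagents that add atoms: none
Why: Suzuki–Miyaura coupling forms C6–C7 with retention of both alkene geometries; the 2E geometry (formyl cis to the diene) is of no consequence, because C11=C7 becomes a single bond in the trienamine and any 2H-pyran valence isomer is in equilibrium with 9.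

Step 7
Reactants: 9 (3E,5E)-dienal carrying the acetal-tethered acrylate
Product: 13 cis-fused isochromene diol (C1 and C12 as CH2OH; 8β-OPMB; C6=C7), via cross-trienamine 10 (not isolated), via cycloadduct dienamine 11 (not isolated), via cycloadduct aldehyde 12 (not isolated)
Conditions: (2R)-2-[diphenyl(trimethylsilyloxy)methyl]pyrrolidine (20 mol%), 2-fluorobenzoic acid (20 mol%), toluene (0.05 M), 40 °C; then THF, LiAlH4, 0 °C
Reagents that add atoms: none
Why: Proposed new method: the amine condenses with the enal of 9 and γ-deprotonation at C8 gives cross-trienamine 10, in which the nitrogen lone pair raises the HOMO of the C8=C7–C6=C5 diene and makes C8 its nucleophilic terminus, so that the tethered acrylate (electrophilic at C9) adds in the polarity-matched sense C8–C9 and C5–C10 in an asynchronous suprafacial [4+2] cycloaddition to dienamine 11, whose hydrolysis releases 12 and the amine before LiAlH4 reduces aldehyde and ester in the same flask. The closest known reaction type is the secondary-amine-catalysed trienamine (cross-trienamine) Diels–Alder reaction of 2,4-dienals with doubly activated alkenes, extended here to an intramolecular (type 1) case in which the six-membered acetal tether makes up for the single activating group. The cyclohexene C5–C10 is closed by the cycloaddition itself and the tetrahydropyran C5–C4–C15–O–C14–C10 by the same C5–C10 bond in the fused mode, the bridged regiochemistry being out of reach of a four-atom tether. C5 and C8 should come out cis because C4 and OPMB are both outside substituents of (E)-configured diene termini, C10 is set by the exo position of the ester and the endo position of the tether CH2 that 2-alkyl-substituted acrylic dienophiles prefer (C14 syn to C4, cis-fused acetal ring), and the absolute configuration is set by the CPh2(OSiMe3) group of the (R)-amine, which covers one face of the W-shaped N–C12=C11–C7=C8 unit so that the acrylate adds to the other. The step therefore needs cross- over linear-trienamine reactivity (the linear isomer would have to form a quaternary C7 and is polarity-mismatched with the tether), exo-ester selectivity and enantiofacial control, whereas C15 is irrelevant because both acetal epimers converge in step 12.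

Step 8
Reactants: 13 cis-fused isochromene diol
Product: 15 triol (6α-OH; H-7 α), via cyclic alkoxyborane 14 (not isolated)
Conditions: BH3·THF (4 equiv), THF, 0 → 25 °C; then NaOH (aq), H2O2, 0 °C
Reagents that add atoms: hydrogen peroxide, OO
Why: Hydroboration–oxidation adds H and B syn, with boron on the less substituted C6 (remote from the allylic C8 oxygen) and from the α face, which is opposite to the pseudoaxial C8 ether, the C4 branch and the C14 branch of the cis-fused acetal ring, so that oxidation with retention should set 6α-OH and 7α-H (C11 arm β) in one operation.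

Step 9
Reactants: 15 triol
Product: 16 lactone aldehyde (6α,12-olide; C1 = CHO)
Conditions: TEMPO (20 mol%), PhI(OAc)2 (4 equiv), CH2Cl2, 25 °C
Reagents that add atoms: none
Why: The oxoammonium oxidation converts both primary alcohols: the C12 aldehyde is trapped by the 6α-hydroxyl as lactol and oxidised on to the trans-fused γ-lactone (oxidative lactonisation of a 1,4-diol), while the neopentylic C1 alcohol stops at the non-enolisable aldehyde.

Step 10
Reactants: 16 lactone aldehyde
Product: 17 vinyl lactone (C1=C2 on C10)
Conditions: Ph3PCH3Br, KN(SiMe3)2, THF, 0 °C; then 16, −78 → 0 °C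
Reagents that add atoms: methyltriphenylphosphonium bromide (as its ylide), C[P+](c1ccccc1)(c1ccccc1)c1ccccc1.[Br-]
Why: Wittig methylenation of the hindered but non-enolisable C1 aldehyde gives the vinyl group, the unstabilised ylide reacting with the aldehyde far faster than with the lactone at low temperature.

Step 11
Reactants: 17 vinyl lactone
Product: 18 lactol (C15 hemiacetal)
Conditions: 1 M HCl, THF, 25 °C
Reagents that add atoms: water, O
Why: Aqueous acid hydrolyses the cyclic methyl acetal (a 2-methoxytetrahydropyran) to the lactol, which opens reversibly to the C15 aldehyde and the free C14 alcohol, while PMB ether, lactone and vinyl group are stable to dilute acid.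

Step 12
Reactants: 18 lactol
Product: 19 hydroxy enal (C4=C3H2 next to C15HO; 14-OH free)
Conditions: 37% aq CH2O, pyrrolidine (20 mol%), propanoic acid (20 mol%), i-PrOH, 45 °C
Reagents that add atoms: formaldehyde, C=O
Why: Amine-catalysed Mannich-type α-methylenation of the aldehyde (through the enamine of the open form of the lactol) installs C3 as the methylene on C4, the only enolisable position of the aldehyde, the lactone not being enolised under these conditions.

Step 13
Reactants: 19 hydroxy enal
Product: 20 14,15-diol
Conditions: NaBH4, CeCl3·7H2O, MeOH, −40 °C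
Reagents that add atoms: none
Why: Luche reduction (1,2-selective) of the 2-substituted acrolein gives the allylic alcohol C15 and leaves the γ-lactone untouched.

Step 14
Reactants: 20 14,15-diol
Product: 21 14,15-bis-TBS ether
Conditions: TBSOTf (2.5 equiv), 2,6-lutidine, CH2Cl2, −78 → 0 °C
Reagents that add atoms: tert-butyldimethylsilyl trifluoromethanesulfonate, CC(C)(C)[Si](C)(C)OS(=O)(=O)C(F)(F)F
Why: Silylation of both primary alcohols (the neopentylic one needs the triflate) protects them against the base of step 15 and the Mitsunobu reaction of step 21.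

Step 15
Reactants: 21 14,15-bis-TBS ether
Product: 24 α-methylene lactone, via Mannich base 22 (not isolated), via ammonium iodide 23 (not isolated)
Conditions: LiN(iPr)2, THF, −78 °C; CH2=NMe2+ I−, −78 → 25 °C; then MeI, MeOH, 25 °C; then NaHCO3 (aq), EtOAc, 25 °C
Reagents that add atoms: dimethyl(methylidene)ammonium iodide, C=[N+](C)C.[I-]
Why: Aminomethylation of the lactone enolate, quaternisation and base-induced elimination (Mannich methylenation) introduce C13 as the exocyclic methylene; C7 is not epimerisable and the C11 stereocentre of 22 is destroyed.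

Step 16
Reactants: 24 α-methylene lactone
Product: 25 8β-alcohol
Conditions: DDQ (1.3 equiv), CH2Cl2/pH 7 buffer, 0 → 25 °C
Reagents that add atoms: none
Why: Oxidative cleavage of the PMB ether (hydride abstraction, hydrolysis of the oxocarbenium ion) frees the 8β-hydroxyl under neutral conditions that spare silyl ethers, alkenes and the α-methylene lactone.

Step 17
Reactants: 26 (2E)-but-2-enal
Product: 27 (2Z)-2-iodobut-2-enal
Conditions: I2, K2CO3, DMAP (20 mol%), THF/H2O, 25 °C
Reagents that add atoms: iodine, II
Why: α-Iodination by conjugate addition of DMAP, iodination of the enolate and elimination gives the thermodynamically preferred Z iodo-enal (iodine cis to methyl).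

Step 18
Reactants: 27 (2Z)-2-iodobut-2-enal
Product: 28 (2Z)-2-iodobut-2-en-1-ol
Conditions: NaBH4, MeOH, 0 °C
Reagents that add atoms: none
Why: 1,2-Reduction of the aldehyde leaves the vinyl iodide and its geometry untouched.

Step 19
Reactants: 28 (2Z)-2-iodobut-2-en-1-ol
Product: 29 TBS ether of 28
Conditions: TBSCl, imidazole, CH2Cl2, 25 °C
Reagents that add atoms: tert-butyldimethylsilyl chloride, CC(C)(C)[Si](C)(C)Cl
Why: Standard silylation of the primary allylic alcohol.

Step 20
Reactants: 29 TBS ether of 28
Product: 31 (2Z)-2-{[(tert-butyldimethylsilyl)oxy]methyl}but-2-enoic acid, via alkenyllithium 30 (not isolated)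
Conditions: t-BuLi (2.1 equiv), Et2O, −78 °C; then CO2 (gas), −78 → 0 °C; then 1 M HCl, 0 °C
Reagents that add atoms: carbon dioxide, O=C=O
Why: Iodine–lithium exchange gives a configurationally stable alkenyllithium that is carboxylated with retention, so that the carboxyl group ends up cis to the methyl group (Z acid).

Step 21
Reactants: 25 8β-alcohol; 31 (2Z)-2-{[(tert-butyldimethylsilyl)oxy]methyl}but-2-enoic acid
Product: 32 8α-ester (tris-TBS ether of the target)
Conditions: PPh3 (2 equiv), diisopropyl azodicarboxylate (2 equiv), toluene, 0 → 25 °C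
Reagents that add atoms: none
Why: Mitsunobu esterification activates the axial 8β-hydroxyl as alkoxyphosphonium ion and the carboxylate of 31 displaces it from the open α face with inversion (SN2), which sets the equatorial 8α-acyloxy centre (8S) and relieves the 1,3-diaxial contact with C14, the Z geometry of the acid not being touched under these neutral conditions.

Step 22
Reactants: 32 8α-ester (tris-TBS ether of the target)
Product: 33 target
Conditions: HF·pyridine, pyridine, THF, 0 → 25 °C
Reagents that add atoms: none
Why: Buffered fluoride cleaves the three silyl ethers without harming the α-methylene lactone or the two esters, and the 8α-ester and the β-oriented C14 hydroxyl are 1,3-trans, so acyl migration is not expected.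

**Compound list**
1 | but-2-yne-1,4-diol | OCC#CCO | starting material
2 | 4-[(4-methoxyphenyl)methoxy]but-2-yn-1-ol | COc1ccc(COCC#CCO)cc1 | intermediate
3 | 4-[(4-methoxyphenyl)methoxy]but-2-ynal | COc1ccc(COCC#CC=O)cc1 | intermediate
4 | (2Z)-3-iodo-4-[(4-methoxyphenyl)methoxy]but-2-enal | O=C/C=C(\I)COCc1ccc(OC)cc1 | intermediate
5 | methyl 2-(hydroxymethyl)prop-2-enoate | C=C(CO)C(=O)OC | starting material
6 | (1Z)-1-methoxybut-1-en-3-yne | C#C/C=C\OC | starting material
7 | methyl 2-{[(1-methoxybut-3-yn-1-yl)oxy]methyl}prop-2-enoate (acetal carbon = C15, both configurations) | C#CCC(OC)OCC(=C)C(=O)OC | intermediate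
8 | methyl 2-({[(3E)-1-methoxy-4-(4,4,5,5-tetramethyl-1,3,2-dioxaborolan-2-yl)but-3-en-1-yl]oxy}methyl)prop-2-enoate | CC1(C)OB(/C=C/CC(OC)OCC(=C)C(=O)OC)OC1(C)C | intermediate
9 | methyl 2-{[((3E,5E)-1-methoxy-5-{[(4-methoxyphenyl)methoxy]methyl}-7-oxohepta-3,5-dien-1-yl)oxy]methyl}prop-2-enoate | O=C/C=C(COCc1ccc(OC)cc1)\C=C\CC(OC)OCC(=C)C(=O)OC | intermediate
10 | cross-trienamine of 9 with the (R)-amine (N on C12; C12=C11 E; C7=C8 with OPMB syn to C11; C5=C6 E; not isolated) | COC(=O)C(=C)COC(OC)C/C=C/C(=C/OCc1ccc(OC)cc1)/C=C/N1CCC[C@@H]1C(c1ccccc1)(c1ccccc1)O[Si](C)(C)C | intermediate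
11 | cycloadduct dienamine (amine on C12; C12=C11–C7=C6; ring system and configuration as in 12; not isolated) | COC(=O)[C@]1(C3)C[C@@H](OCc4ccc(OC)cc4)C(/C=C/N5CCC[C@@H]5C(c5ccccc5)(c5ccccc5)O[Si](C)(C)C)=C[C@H]1CC(OC)O3 | intermediate
12 | methyl cis-3-methoxy-7-[(4-methoxyphenyl)methoxy]-6-(2-oxoethyl)-3,4,4a,7,8,8a-hexahydro-1H-isochromene-8a-carboxylate (H-5 α; 8β-OPMB; on C10: C14 β and ester C1 α; not isolated) | COC(=O)[C@]1(C3)C[C@@H](OCc4ccc(OC)cc4)C(CC=O)=C[C@H]1CC(OC)O3 | intermediate
13 | 2-{cis-8a-(hydroxymethyl)-3-methoxy-7-[(4-methoxyphenyl)methoxy]-3,4,4a,7,8,8a-hexahydro-1H-isochromen-6-yl}ethanol (configuration as 12) | OC[C@]1(C3)C[C@@H](OCc4ccc(OC)cc4)C(CCO)=C[C@H]1CC(OC)O3 | intermediate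
14 | cyclic alkoxyborane (boron on C6 α and on the C12 oxygen; drawn with the C1 hydroxyl free; not isolated) | OC[C@]1(C3)C[C@@H](OCc5ccc(OC)cc5)[C@H]4CCOB[C@@H]4[C@H]1CC(OC)O3 | intermediate
15 | triol: 6α-hydroxy-7α-H hydration product of 13 (C11 arm β) | OC[C@]1(C3)C[C@@H](OCc4ccc(OC)cc4)[C@@H](CCO)[C@H](O)[C@H]1CC(OC)O3 | intermediate
16 | lactone aldehyde: trans-fused 6α,12-γ-lactone (H-6 β, H-7 α); C1 formyl α on C10; 8β-OPMB; C14–O–C15 cyclic methyl acetal | O=C[C@]1(C3)C[C@@H](OCc4ccc(OC)cc4)[C@H]2CC(=O)O[C@@H]2[C@H]1CC(OC)O3 | intermediate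
17 | vinyl lactone: as 16 with C1=C2 vinyl on C10 | C=C[C@]1(C3)C[C@@H](OCc4ccc(OC)cc4)[C@H]2CC(=O)O[C@@H]2[C@H]1CC(OC)O3 | intermediate
18 | lactol: as 17 with C15 hemiacetal OH | C=C[C@]1(C3)C[C@@H](OCc4ccc(OC)cc4)[C@H]2CC(=O)O[C@@H]2[C@H]1CC(O)O3 | intermediate
19 | hydroxy enal: 14-hydroxy; C4(=C3H2)–C15HO on C5 (in equilibrium with its lactol); 8β-OPMB; 6α,12-olide | C=C[C@]1(CO)C[C@@H](OCc3ccc(OC)cc3)[C@H]2CC(=O)O[C@@H]2[C@H]1C(=C)C=O | intermediate
20 | 14,15-diol: 8β-OPMB-14,15-dihydroxyelema-1,3-dien-12,6α-olide | C=C[C@]1(CO)C[C@@H](OCc3ccc(OC)cc3)[C@H]2CC(=O)O[C@@H]2[C@H]1C(=C)CO | intermediate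
21 | 14,15-bis-TBS ether of 20 | C=C[C@]1(CO[Si](C)(C)C(C)(C)C)C[C@@H](OCc3ccc(OC)cc3)[C@H]2CC(=O)O[C@@H]2[C@H]1C(=C)CO[Si](C)(C)C(C)(C)C | intermediate
22 | Mannich base: 11-(dimethylaminomethyl) derivative of 21 (not isolated) | C=C[C@]1(CO[Si](C)(C)C(C)(C)C)C[C@@H](OCc3ccc(OC)cc3)[C@H]2C(CN(C)C)C(=O)O[C@@H]2[C@H]1C(=C)CO[Si](C)(C)C(C)(C)C | intermediate
23 | trimethylammonium iodide of 22 (not isolated) | C=C[C@]1(CO[Si](C)(C)C(C)(C)C)C[C@@H](OCc3ccc(OC)cc3)[C@H]2C(C[N+](C)(C)C)C(=O)O[C@@H]2[C@H]1C(=C)CO[Si](C)(C)C(C)(C)C.[I-] | intermediate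
24 | α-methylene lactone: 8β-OPMB-14,15-bis-TBS-elema-1,3,11(13)-trien-12,6α-olide | C=C[C@]1(CO[Si](C)(C)C(C)(C)C)C[C@@H](OCc3ccc(OC)cc3)[C@H]2C(=C)C(=O)O[C@@H]2[C@H]1C(=C)CO[Si](C)(C)C(C)(C)C | intermediate
25 | 8β-alcohol: 8β-hydroxy-14,15-bis-TBS-elema-1,3,11(13)-trien-12,6α-olide | C=C[C@]1(CO[Si](C)(C)C(C)(C)C)C[C@@H](O)[C@H]2C(=C)C(=O)O[C@@H]2[C@H]1C(=C)CO[Si](C)(C)C(C)(C)C | intermediate
26 | (2E)-but-2-enal | C/C=C/C=O | starting material
27 | (2Z)-2-iodobut-2-enal | C/C=C(\I)C=O | intermediate
28 | (2Z)-2-iodobut-2-en-1-ol | C/C=C(\I)CO | intermediate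
29 | tert-butyl{[(2Z)-2-iodobut-2-en-1-yl]oxy}dimethylsilane | C/C=C(\I)CO[Si](C)(C)C(C)(C)C | intermediate
30 | alkenyllithium from 29 (lithium in place of iodine; not isolated) | C/C=C(\[Li])CO[Si](C)(C)C(C)(C)C | intermediate
31 | (2Z)-2-{[(tert-butyldimethylsilyl)oxy]methyl}but-2-enoic acid | C/C=C(/CO[Si](C)(C)C(C)(C)C)C(=O)O | intermediate
32 | 8α-ester: tris-TBS ether of 33 | C=C[C@]1(CO[Si](C)(C)C(C)(C)C)C[C@H](OC(=O)/C(=C\C)CO[Si](C)(C)C(C)(C)C)[C@H]2C(=C)C(=O)O[C@@H]2[C@H]1C(=C)CO[Si](C)(C)C(C)(C)C | intermediate
33 | (5S,6R,7R,8S,10R)-8-{[(2Z)-2-(hydroxymethyl)but-2-enoyl]oxy}-14,15-dihydroxyelema-1,3,11(13)-trien-12,6-olide (CNP0338073.1) | C=C[C@]1(CO)C[C@H](OC(=O)/C(=C\C)CO)[C@H]2C(=C)C(=O)O[C@@H]2[C@H]1C(=C)CO | target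

Total step count: 22. Longest linear sequence: 16 steps (1–3, 6–16, 21, 22).

**Steps most likely to fail**

Step 7 (proposed new method). The singly activated acrylate may add too slowly to the catalytically generated trienamine, so that turnover stalls and the enol ether and acetal are slowly hydrolysed in the acidic, water-containing medium. The ester may also take the endo position (trans-fused acetal ring), and facial shielding may be incomplete; if only the sense of induction is opposite to the model, the (S)-amine is used instead. Fallback, setting out from 9 and coming back at 13: 9 is condensed with one equivalent of the same (R)-amine under dehydrating conditions (benzene, molecular sieves) and the trienamine 10 is isolated. It is cyclised thermally in dry toluene (80–110 °C) without acid or water to dienamine 11, the auxiliary is removed by hydrolysis (AcOH, H2O, THF) to give 12, and LiAlH4 then gives 13. This is the classical stoichiometric, auxiliary-bound aminodiene Diels–Alder reaction; it removes catalyst turnover and the hydrolytic medium from the cycloaddition and makes no compound outside the list (F0).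

Step 8. The borane may attack both alkene faces (the cis-fused ring system is conformationally mobile), which would scramble C6 and C7 together. Fallback, setting out from 13 and coming back at 15: the unhindered C12 hydroxyl is silylated selectively (TBDPSCl, imidazole, −20 °C) to the mono-TBDPS ether F1. The neopentylic C1 hydroxyl is converted with 1,1,3,3-tetramethyldisilazane into the dimethylsilyl ether F2. Pt2(dvs)3 (a zerovalent platinum complex) then effects intramolecular hydrosilylation, in which the tether can deliver Si–H only to the α face (silicon to C6, hydrogen to C7, syn), giving the cyclic siloxane F3. Tamao–Fleming oxidation (KF, KHCO3, H2O2) with retention gives the 6α-alcohol F4, and Bu4NF removes the TBDPS group to give 15.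

Step 21. Elimination of the activated axial alcohol toward C7 (giving a diene conjugated with the lactone) may outrun the slow SN2 attack of the hindered, weakly acidic carboxylate, and the Z acid may isomerise. Fallback, setting out from 25 and coming back at 32: Mitsunobu inversion with the small, more acidic chloroacetic acid (PPh3, diisopropyl azodicarboxylate) gives the 8α-chloroacetate F5. DABCO in ethanol removes the chloroacetyl group selectively to give the 8α-alcohol F6. Yamaguchi esterification (31, 2,4,6-trichlorobenzoyl chloride, Et3N; then F6, DMAP, toluene) proceeds with retention at C8 and gives 32.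

Further compounds
F0 | step 7 | none | none
F1 | step 8 | mono-TBDPS ether of 13 (C12–O–SiPh2tBu; C1–OH free) | OC[C@]1(C3)C[C@@H](OCc4ccc(OC)cc4)C(CCO[Si](c5ccccc5)(c5ccccc5)C(C)(C)C)=C[C@H]1CC(OC)O3
F2 | step 8 | C1 dimethylsilyl ether of F1 | C[SiH](C)OC[C@]1(C3)C[C@@H](OCc4ccc(OC)cc4)C(CCO[Si](c5ccccc5)(c5ccccc5)C(C)(C)C)=C[C@H]1CC(OC)O3
F3 | step 8 | cyclic siloxane (SiMe2 bridging the C1 oxygen and C6 α; H-7 α) | C[Si]5(C)OC[C@]1(C3)C[C@@H](OCc4ccc(OC)cc4)[C@@H](CCO[Si](c6ccccc6)(c6ccccc6)C(C)(C)C)[C@H]5[C@H]1CC(OC)O3
F4 | step 8 | 6α-alcohol (12-O-TBDPS ether of 15) | OC[C@]1(C3)C[C@@H](OCc4ccc(OC)cc4)[C@@H](CCO[Si](c5ccccc5)(c5ccccc5)C(C)(C)C)[C@H](O)[C@H]1CC(OC)O3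
F5 | step 21 | 8α-chloroacetate of the C8 epimer of 25 | C=C[C@]1(CO[Si](C)(C)C(C)(C)C)C[C@H](OC(=O)CCl)[C@H]2C(=C)C(=O)O[C@@H]2[C@H]1C(=C)CO[Si](C)(C)C(C)(C)C
F6 | step 21 | 8α-alcohol (C8 epimer of 25) | C=C[C@]1(CO[Si](C)(C)C(C)(C)C)C[C@H](O)[C@H]2C(=C)C(=O)O[C@@H]2[C@H]1C(=C)CO[Si](C)(C)C(C)(C)C
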